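The quinone ring is not bought as an arene; it is assembled on the head of the finished C20 chain. Ring numbering: C1(=O)–C2(CH3)=C3H–C4(=O)–C5(chain)=C6H. C4 and C1 come from two CO ligands of Cr(CO)6, C2–C3 with the C2 methyl from propyne, and C5–C6 from a 2-bromoallyl unit. The key step, a Dötz benzannulation of an acyclic alkenyl(methoxy)carbene chromium complex with propyne, makes three ring bonds and closes the ring at C1–C6 by electrocyclisation of a dienylketene; Ce(IV) then gives the quinone. It exploits the para-dioxygenated ring and the C2 methyl beside C1. The precursor is the carbene complex carrying the unprotected anti-diol chain.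

Key step: step 10

Assumption: the secondary and tertiary side-chain hydroxyls are carried unprotected, so the aluminium and lithium reagents are charged with one extra equivalent per OH.

Step 1
Reactants: 1 geraniol
Product: 2 (2R,3R)-2,3-epoxygeraniol
Conditions: Ti(OiPr)4 (5 mol %), D-(−)-diisopropyl tartrate (6 mol %), t-BuOOH, 4 Å MS, CH2Cl2, −20 °C
Reagents that add atoms: tert-butyl hydroperoxide, CC(C)(C)OO
Why: Sharpless asymmetric epoxidation reacts only at the allylic 2,3-olefin (the 6,7-olefin is untouched), and the D-(−)-tartrate ligand should set C2 and C3 as (2R,3R) by reagent-controlled face selection.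

Step 2
Reactants: 2 (2R,3R)-2,3-epoxygeraniol
Product: 3 (2R,3S)-3,7-dimethyloct-6-ene-1,2,3-triol
Conditions: HClO4 (3 mol %), THF/H2O (3:1), 0 °C → rt
Reagents that add atoms: water, O
Why: Acid-catalysed epoxide hydrolysis in which water should attack the protonated epoxide at the tertiary C3 with inversion while C2 keeps its oxygen, turning the trans-epoxide into the anti (2R,3S) diol array.

Step 3
Reactants: 3 (2R,3S)-3,7-dimethyloct-6-ene-1,2,3-triol
Product: 5 (2S)-6-methyl-2-[(2R)-oxiran-2-yl]hept-5-en-2-ol, via primary monotosylate 4 (not isolated)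
Conditions: TsCl (1.05 equiv), Bu2SnO (2 mol %), Et3N, CH2Cl2, 0 °C; then K2CO3, MeOH, 0 °C → rt, short contact
Reagents that add atoms: none
Why: Tin-catalysed selective sulfonylation of the primary hydroxyl followed by Williamson-type 3-exo-tet closure by the secondary alkoxide, so that C2 keeps its oxygen and configuration; short base contact limits Payne rearrangement.

Step 4
Reactants: 5 (2S)-6-methyl-2-[(2R)-oxiran-2-yl]hept-5-en-2-ol; 6 1-(trimethylsilyl)propyne
Product: 9 (5R,6S)-6,10-dimethylundec-9-en-1-yne-5,6-diol, via lithiated silylpropyne 7 (not isolated), via silylated alkynediol 8 (not isolated)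
Conditions: 6 (2.5 equiv), n-BuLi (2.5 equiv), THF, −78 → −20 °C; then 5, DMPU, −78 °C → rt; then MeOH, K2CO3, rt
Reagents that add atoms: none
Why: Propargylic lithiation of the silylpropyne and SN2 opening of the terminal epoxide at its CH2 carbon (one equivalent of base is spent on the tertiary OH) leave both stereocentres untouched; methanolic carbonate then cleaves the alkynyl C–Si bond.

Step 5
Reactants: 9 (5R,6S)-6,10-dimethylundec-9-en-1-yne-5,6-diol
Product: 11 (1E,5R,6S)-1-iodo-2,6,10-trimethylundeca-1,9-diene-5,6-diol, via alkenylalane 10 (not isolated)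
Conditions: Me3Al (5 equiv), Cp2ZrCl2 (0.5 equiv), CH2Cl2, 0 °C → rt; then I2 (1.05 equiv), THF, −30 °C
Reagents that add atoms: trimethylaluminium, C[Al](C)C; iodine, II
Why: Negishi zirconium-catalysed syn-carboalumination of the terminal alkyne (methyl to the internal carbon) and iodinolysis with retention should give the (E)-iodoalkene, the hydroxyls riding through as aluminium alkoxides.

Step 6
Reactants: 12 but-3-yn-1-ol; 13 2,3-dibromopropene
Product: 15 (3E)-6-bromo-3-methylhepta-3,6-dien-1-ol, via alkenylalane 14 (not isolated)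
Conditions: Me3Al (3 equiv), Cp2ZrCl2 (0.25 equiv), CH2Cl2, 0 °C → rt; then 13 (1.5 equiv), Pd(PPh3)4 (3 mol %), THF, 0 °C → rt
Reagents that add atoms: trimethylaluminium, C[Al](C)C
Why: Negishi carboalumination followed by palladium-catalysed allylation of the alkenylalane at the allylic C–Br bond of 13 (the vinylic C–Br bond is kept) should give the E-trisubstituted skipped diene with retention of geometry.

Step 7
Reactants: 15 (3E)-6-bromo-3-methylhepta-3,6-dien-1-ol
Product: 16 (4E)-2-bromo-7-iodo-5-methylhepta-1,4-diene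
Conditions: I2, PPh3, imidazole, CH2Cl2, 0 °C
Reagents that add atoms: iodine, II
Why: Appel-type iodination of the primary alcohol under neutral conditions, which leave the vinyl bromide and the skipped diene intact.

Step 8
Reactants: 16 (4E)-2-bromo-7-iodo-5-methylhepta-1,4-diene; 11 (1E,5R,6S)-1-iodo-2,6,10-trimethylundeca-1,9-diene-5,6-diol
Product: 18 (4E,8E,12R,13S)-2-bromo-5,9,13,17-tetramethyloctadeca-1,4,8,16-tetraene-12,13-diol, via alkylzinc iodide 17 (not isolated)
Conditions: 16 (1.5 equiv), Zn dust, LiCl, THF, 25 °C; then 11, Pd(PPh3)4 (5 mol %), THF, 0 °C → rt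
Reagents that add atoms: none
Why: Zinc insertion into the primary C–I bond and Negishi sp3–sp2 coupling, in which oxidative addition should select the alkenyl iodide over the 2-bromoalkene and the E geometry of 11 is retained.

Step 9
Reactants: 18 (4E,8E,12R,13S)-2-bromo-5,9,13,17-tetramethyloctadeca-1,4,8,16-tetraene-12,13-diol; 19 hexacarbonylchromium
Product: 22 pentacarbonyl[(4E,8E,12R,13S)-12,13-dihydroxy-1-methoxy-5,9,13,17-tetramethyl-2-methylideneoctadeca-4,8,16-trien-1-ylidene]chromium, via alkenyllithium 20 (not isolated), via lithium acylchromate 21 (not isolated)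
Conditions: t-BuLi (4.2 equiv), THF, −78 °C; then Cr(CO)6 (1.2 equiv), −78 °C → rt; then solvent removed, H2O/CH2Cl2, Me3OBF4, 0 °C
Reagents that add atoms: trimethyloxonium tetrafluoroborate, C[O+](C)C.F[B-](F)(F)F
Why: Fischer carbene synthesis by Br–Li exchange (two equivalents of t-BuLi first form the dialkoxide), addition of the alkenyllithium to a CO ligand and O-methylation of the acylmetalate in water, where the alkoxides are reprotonated and stay unmethylated.

Step 10
Reactants: 22 carbene complex; 23 propyne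
Product: 25 2-[(2E,6E,10R,11S)-10,11-dihydroxy-3,7,11,15-tetramethylhexadeca-2,6,14-trien-1-yl]-5-methylcyclohexa-2,5-diene-1,4-dione, via hydroquinone monomethyl ether 24 (not isolated)
Conditions: propyne (5 equiv), THF, 50 °C, sealed tube; then CAN (5.5 equiv), MeCN/H2O, 0 °C, 10 min
Reagents that add atoms: water, O
Why: Dötz benzannulation: CO loss from 22, insertion of propyne into the Cr=C bond and CO insertion should give the chromium-bound dienylketene O=C=C(CH3)–CH=C(OCH3)–C(R)=CH2, whose closure joins the ketene carbon (ring C1) to the terminal CH2 (ring C6); tautomerisation gives the Cr(CO)3-bound phenol 24, which Ce(IV) decomplexes and oxidises (water adds at C4, methanol leaves) to the quinone. The closest known reaction type is the benzannulation of α-substituted alkenyl(alkoxy)carbene chromium complexes with terminal alkynes followed by ceric oxidation. The one ring is closed by a thermal disrotatory 6π-electrocyclisation of the hexatriene C1=C2–C3=C4–C5=C6 of the metal-bound dienylketene. No stereocentre is formed, and the side-chain stereocentres and E-olefins are remote and untouched. The step needs regioselective alkyne insertion: the larger alkyne substituent (CH3 rather than H) is placed next to the CO-derived carbon, which should give the 2-methyl-5-alkyl (para) pattern rather than the 2,6-isomer, and the unsubstituted CH2 terminus lets the cyclohexadienone tautomerise to the phenol. Chemoselectivity rests on the inertness of isolated trisubstituted olefins and hydroxyls toward the carbene at 50 °C and on brief Ce(IV) contact at 0 °C.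

Step 11
Reactants: 25 quinone diol
Product: 26 chabrolobenzoquinone H
Conditions: Ac2O, pyridine, CH2Cl2, 0 °C → rt
Reagents that add atoms: acetic anhydride, CC(=O)OC(C)=O
Why: Chemoselective acylation of the secondary alcohol; the neighbouring tertiary carbinol is too hindered to be acetylated under these conditions.

Compound list
1 | geraniol, (2E)-3,7-dimethylocta-2,6-dien-1-ol | CC(C)=CCC/C(C)=C/CO | starting material
2 | (2R,3R)-2,3-epoxygeraniol, [(2R,3R)-3-methyl-3-(4-methylpent-3-en-1-yl)oxiran-2-yl]methanol | OC[C@H]1O[C@]1(C)CCC=C(C)C | intermediate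
3 | (2R,3S)-3,7-dimethyloct-6-ene-1,2,3-triol | OC[C@@H](O)[C@@](C)(O)CCC=C(C)C | intermediate
4 | (2R,3S)-2,3-dihydroxy-3,7-dimethyloct-6-en-1-yl 4-methylbenzenesulfonate | Cc1ccc(cc1)S(=O)(=O)OC[C@@H](O)[C@@](C)(O)CCC=C(C)C | intermediate
5 | (2S)-6-methyl-2-[(2R)-oxiran-2-yl]hept-5-en-2-ol | C1O[C@H]1[C@@](C)(O)CCC=C(C)C | intermediate
6 | 1-(trimethylsilyl)propyne | CC#C[Si](C)(C)C | starting material
7 | [3-(trimethylsilyl)prop-2-yn-1-yl]lithium | [Li]CC#C[Si](C)(C)C | intermediate
8 | (5R,6S)-6,10-dimethyl-1-(trimethylsilyl)undec-9-en-1-yne-5,6-diol | C[Si](C)(C)C#CCC[C@@H](O)[C@@](C)(O)CCC=C(C)C | intermediate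
9 | (5R,6S)-6,10-dimethylundec-9-en-1-yne-5,6-diol | C#CCC[C@@H](O)[C@@](C)(O)CCC=C(C)C | intermediate
10 | (E)-alkenyl(dimethyl)alane from syn-addition of CH3–Al across the alkyne of 9, both hydroxyls as O–AlMe2 | C[Al](C)/C=C(\C)CC[C@@H](O[Al](C)C)[C@@](C)(O[Al](C)C)CCC=C(C)C | intermediate
11 | (1E,5R,6S)-1-iodo-2,6,10-trimethylundeca-1,9-diene-5,6-diol | I/C=C(\C)CC[C@@H](O)[C@@](C)(O)CCC=C(C)C | intermediate
12 | but-3-yn-1-ol | C#CCCO | starting material
13 | 2,3-dibromopropene | C=C(Br)CBr | starting material
14 | (E)-alkenyl(dimethyl)alane from syn-addition of CH3–Al across the alkyne of 12, hydroxyl as O–AlMe2 | C[Al](C)/C=C(\C)CCO[Al](C)C | intermediate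
15 | (3E)-6-bromo-3-methylhepta-3,6-dien-1-ol | OCC/C(C)=C/CC(Br)=C | intermediate
16 | (4E)-2-bromo-7-iodo-5-methylhepta-1,4-diene | C=C(Br)C/C=C(C)/CCI | intermediate
17 | [(3E)-6-bromo-3-methylhepta-3,6-dien-1-yl]zinc iodide | C=C(Br)C/C=C(C)/CC[Zn]I | intermediate
18 | (4E,8E,12R,13S)-2-bromo-5,9,13,17-tetramethyloctadeca-1,4,8,16-tetraene-12,13-diol | C=C(Br)C/C=C(C)/CC/C=C(C)/CC[C@@H](O)[C@@](C)(O)CCC=C(C)C | intermediate
19 | hexacarbonylchromium | O=C=[Cr](=C=O)(=C=O)(=C=O)(=C=O)=C=O | starting material
20 | 2-lithio-1,4-diene from Br–Li exchange of 18, both hydroxyls as lithium alkoxides | [Li]C(=C)C/C=C(C)/CC/C=C(C)/CC[C@@H](O[Li])[C@@](C)(O[Li])CCC=C(C)C | intermediate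
21 | lithium acyl(pentacarbonyl)chromate from 20 and Cr(CO)6, both hydroxyls as lithium alkoxides | [Li]OC(=[Cr](=C=O)(=C=O)(=C=O)(=C=O)=C=O)C(=C)C/C=C(C)/CC/C=C(C)/CC[C@@H](O[Li])[C@@](C)(O[Li])CCC=C(C)C | intermediate
22 | pentacarbonyl[(4E,8E,12R,13S)-12,13-dihydroxy-1-methoxy-5,9,13,17-tetramethyl-2-methylideneoctadeca-4,8,16-trien-1-ylidene]chromium | COC(=[Cr](=C=O)(=C=O)(=C=O)(=C=O)=C=O)C(=C)C/C=C(C)/CC/C=C(C)/CC[C@@H](O)[C@@](C)(O)CCC=C(C)C | intermediate
23 | propyne | CC#C | starting material
24 | 5-[(2E,6E,10R,11S)-10,11-dihydroxy-3,7,11,15-tetramethylhexadeca-2,6,14-trien-1-yl]-4-methoxy-2-methylphenol (formed as its Cr(CO)3 complex) | COc1cc(C)c(O)cc1C/C=C(C)/CC/C=C(C)/CC[C@@H](O)[C@@](C)(O)CCC=C(C)C | intermediate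
25 | 2-[(2E,6E,10R,11S)-10,11-dihydroxy-3,7,11,15-tetramethylhexadeca-2,6,14-trien-1-yl]-5-methylcyclohexa-2,5-diene-1,4-dione | CC1=CC(=O)C(C/C=C(C)/CC/C=C(C)/CC[C@@H](O)[C@@](C)(O)CCC=C(C)C)=CC1=O | intermediate
26 | chabrolobenzoquinone H, the (10R)-acetate of 25 with free (11S) tertiary hydroxyl | CC(=O)O[C@H](CC/C(C)=C/CC/C(C)=C/CC1=CC(=O)C(C)=CC1=O)[C@@](C)(O)CCC=C(C)C | target

Total step count: 11. Longest linear sequence: 9 steps (1, 2, 3, 4, 5, 8, 9, 10, 11); steps 6 and 7 form the side branch.

Steps most likely to fail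

Step 10. Two processes threaten the one-pot sequence: hydroxyl capture of the vinylketene during the benzannulation, and Ce(IV) over-oxidation (glycol cleavage) of the unprotected diol, with the sensitive quinone then still having to survive acetylation. The fallback re-orders the endgame so that the oxidant meets the acetate and the quinone appears last. Setting out from 22, the benzannulation with propyne is run with TBSCl and i-Pr2NEt present (THF, 50 °C, then air) to give the aryl silyl ether F1. Ac2O, pyridine and DMAP acetylate its secondary alcohol to give the aryl silyl ether acetate F2. CAN in MeCN/H2O then oxidises the silyl methyl hydroquinone diether directly to the quinone, and the route is rejoined at 26.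

Step 9. The polylithiated intermediate may aggregate or transfer a proton from the doubly allylic CH2 to the alkenyllithium, so that little acylmetalate forms. The fallback removes the alkoxides. Setting out from 18, TMSCl and imidazole in DMF give the bis(trimethylsilyl) ether F3. t-BuLi (2 equiv, THF, −78 °C) gives the silylated alkenyllithium F4, Cr(CO)6 the silylated lithium acylchromate F5, and MeOTf in CH2Cl2 the bis-silylated carbene complex F6. Brief dilute HCl in THF removes both silyl groups, and the route is rejoined at 22.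

Step 8. Chemoselectivity between C–I and C–Br oxidative addition may erode and lead to oligomerisation of the bromoalkene-bearing zinc reagent. The fallback is linear and introduces the vinyl bromide only after all zinc chemistry. Setting out from 11, Negishi coupling with [4-(trimethylsilyl)but-3-yn-1-yl]zinc bromide F7 (from commercial (4-bromobut-1-yn-1-yl)trimethylsilane and zinc) gives the silylated enyne diol F8. K2CO3 in MeOH gives the terminal enyne diol F9. A second zirconium-catalysed carboalumination gives the alkenylalane F10, which is allylated with 13 under Pd(PPh3)4; the route is rejoined at 18, and steps 6 and 7 are then not needed.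

Further compounds
F1 | step 10 | tert-butyldimethylsilyl ether of phenol 24, side-chain diol free | COc1cc(C)c(O[Si](C)(C)C(C)(C)C)cc1C/C=C(C)/CC/C=C(C)/CC[C@@H](O)[C@@](C)(O)CCC=C(C)C
F2 | step 10 | (10R)-acetate of F1, tertiary hydroxyl free | COc1cc(C)c(O[Si](C)(C)C(C)(C)C)cc1C/C=C(C)/CC/C=C(C)/CC[C@@H](OC(C)=O)[C@@](C)(O)CCC=C(C)C
F3 | step 9 | bis(trimethylsilyl) ether of 18 | C=C(Br)C/C=C(C)/CC/C=C(C)/CC[C@@H](O[Si](C)(C)C)[C@@](C)(O[Si](C)(C)C)CCC=C(C)C
F4 | step 9 | 2-lithio-1,4-diene from Br–Li exchange of F3 | [Li]C(=C)C/C=C(C)/CC/C=C(C)/CC[C@@H](O[Si](C)(C)C)[C@@](C)(O[Si](C)(C)C)CCC=C(C)C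
F5 | step 9 | lithium acyl(pentacarbonyl)chromate from F4 | [Li]OC(=[Cr](=C=O)(=C=O)(=C=O)(=C=O)=C=O)C(=C)C/C=C(C)/CC/C=C(C)/CC[C@@H](O[Si](C)(C)C)[C@@](C)(O[Si](C)(C)C)CCC=C(C)C
F6 | step 9 | bis(trimethylsilyl) ether of carbene complex 22 | COC(=[Cr](=C=O)(=C=O)(=C=O)(=C=O)=C=O)C(=C)C/C=C(C)/CC/C=C(C)/CC[C@@H](O[Si](C)(C)C)[C@@](C)(O[Si](C)(C)C)CCC=C(C)C
F7 | step 8 | [4-(trimethylsilyl)but-3-yn-1-yl]zinc bromide | C[Si](C)(C)C#CCC[Zn]Br
F8 | step 8 | (5E,9R,10S)-6,10,14-trimethyl-1-(trimethylsilyl)pentadeca-5,13-dien-1-yne-9,10-diol | C[Si](C)(C)C#CCC/C=C(C)/CC[C@@H](O)[C@@](C)(O)CCC=C(C)C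
F9 | step 8 | (5E,9R,10S)-6,10,14-trimethylpentadeca-5,13-dien-1-yne-9,10-diol | C#CCC/C=C(C)/CC[C@@H](O)[C@@](C)(O)CCC=C(C)C
F10 | step 8 | (E)-alkenyl(dimethyl)alane from syn-addition of CH3–Al across the alkyne of F9, both hydroxyls as O–AlMe2 | C[Al](C)/C=C(\C)CC/C=C(C)/CC[C@@H](O[Al](C)C)[C@@](C)(O[Al](C)C)CCC=C(C)C
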